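**Retrosynthetic overview**
1. The route rests on the two-carbon bridge C7–C10–C11–C3 that spans the endo faces of ring A (C1–C5, C9) and ring B (C5–C9, C1) of the bicyclo[3.3.1]nonane core, with C11 shared with the cyclopentane C3–C11–C12–C13–C14. Annulation puts a C7 substituent exo, but the bridge needs the C7–C10 bond endo; a planar C7 radical removes this mismatch.
2. Target ⇒ bare tetracyclic trione: the C1 isobutyryl and C5 geranyl groups go on last by two bridgehead lithiations.
3. Tetracyclic trione ⇒ exo-C7 N-acyloxyphthalimide carrying a spiro-methylenecyclopentane at C3 (C11=C10H2 endo): C7–C10 by decarboxylative 7-endo radical closure.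
4. Spiro ring: C3–C14 by exo-face enolate alkylation, C3–C11 by Negishi coupling of a C3 iodide with a ketone-derived alkenyl triflate. Core: Effenberger annulation of malonyl dichloride onto the silyl enol ether of methyl (S)-2,2-dimethyl-4-oxocyclohexane-1-carboxylate (from Hagemann's ester, resolved).
5. Order of ring formation: ring B (from Hagemann's ester) → ring A (step 6) → cyclopentane (step 13) → the two seven-membered rings (step 16).

Key step: step 16

Numbering used throughout: core C1–C9 (C1 next to C8 and later isobutyryl-bearing, C5 later geranyl-bearing, C8 = CMe2, C9 = bridging C=O); bridge C7–C10H2–C11H–C3; cyclopentane C3–C11–C12(Me2)–C13–C14; "exo" at C3 or C7 means pointing away from the other ring, "endo" pointing towards it.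

Assumption: which enantiomer of 1-phenylethylamine gives the less soluble salt with the (S)-acid cannot be predicted; amine 4 is defined as the one that does.

**Step 1**
Reactants: 1 ethyl 2-methyl-4-oxocyclohex-2-ene-1-carboxylate (Hagemann's ester; racemic)
Product: 2 ethyl 2,2-dimethyl-4-oxocyclohexane-1-carboxylate (racemic)
Conditions: Me2CuLi (from MeLi, CuI), Et2O, −20 → 0 °C; aq. NH4Cl
Reagents that add atoms: lithium dimethylcuprate, [Li+].C[Cu-]C (made in the flask from methyllithium, [Li]C, and CuI)
Why: Conjugate addition of a Gilman cuprate to the β-methyl enone installs the second methyl group of the future C8 gem-dimethyl unit; the only stereocentre (future C7) stays racemic.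

**Step 2**
Reactants: 2 ethyl 2,2-dimethyl-4-oxocyclohexane-1-carboxylate
Product: 3 2,2-dimethyl-4-oxocyclohexane-1-carboxylic acid (racemic)
Conditions: LiOH·H2O, THF/MeOH/H2O, 50 °C; then 1 M HCl
Reagents that add atoms: lithium hydroxide, [Li+].[OH-]
Why: Ester saponification, slow but clean next to the quaternary carbon, should deliver the acid needed for salt resolution.

**Step 3**
Reactants: 3 racemic 2,2-dimethyl-4-oxocyclohexane-1-carboxylic acid; 4 1-phenylethylamine (the enantiomer selected to crystallise with the (S)-acid)
Product: 5 1-phenylethylammonium (S)-2,2-dimethyl-4-oxocyclohexane-1-carboxylate (crystalline salt)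
Conditions: 4 (1.0 equiv), EtOAc/EtOH, 70 → 5 °C; recrystallise to constant rotation
Reagents that add atoms: none
Why: Classical resolution by crystallisation of diastereomeric ammonium carboxylate salts should give the (S)-acid salt, which fixes the absolute configuration of the future C7 and, through the annulation, of the whole bicycle.

**Step 4**
Reactants: 5 1-phenylethylammonium (S)-carboxylate salt
Product: 7 methyl (S)-2,2-dimethyl-4-oxocyclohexane-1-carboxylate, via free (S)-acid 6 (not isolated)
Conditions: 1 M HCl/Et2O partition; then TMSCHN2, PhMe/MeOH 4:1, 0 °C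
Reagents that add atoms: trimethylsilyldiazomethane, C[Si](C)(C)C=[N+]=[N-]
Why: Acid liberation and diazoalkane esterification are non-epimerising; the methyl ester is chosen because it can later be removed by SN2 dealkylation without a nucleophile touching the triketone.

**Step 5**
Reactants: 7 methyl (S)-2,2-dimethyl-4-oxocyclohexane-1-carboxylate
Product: 9 methyl (S)-6,6-dimethyl-4-(trimethylsilyloxy)cyclohex-3-ene-1-carboxylate, via lithium enolate 8 (not isolated)
Conditions: LDA (1.05 equiv), THF, −78 °C; TMSCl, −78 → 0 °C
Reagents that add atoms: chlorotrimethylsilane, C[Si](C)(C)Cl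
Why: Kinetic deprotonation at the less hindered α-CH2 (future C5, remote from the gem-dimethyl group) followed by O-silylation should give the silyl enol ether, the ester α-proton being far less acidic than the ketone α-protons.

**Step 6**
Reactants: 9 silyl enol ether; 10 malonyl dichloride
Product: 11 methyl (7S)-4-hydroxy-8,8-dimethyl-2,9-dioxobicyclo[3.3.1]non-3-ene-7-carboxylate (enolised trione; ester exo)
Conditions: 10 (1.1 equiv), Et2O, −20 °C → rt; then aq. KOH, BnEt3NCl (cat.), rt; HCl to pH 2
Reagents that add atoms: none
Why: Effenberger annulation (C-acylation at C5, then intramolecular C-acylation at C1) builds ring A diaxially on the chair of ring B with the C7 ester equatorial, so the bridge forms anti to the ester (exo) and C1/C5 are set relative to C7; the minor endo diastereomer must be removed here because after decarboxylation it would lead into the enantiomeric series.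

**Step 7**
Reactants: 11 enolised bicyclic trione ester
Product: 12 methyl (7S)-4-methoxy-8,8-dimethyl-2,9-dioxobicyclo[3.3.1]non-3-ene-7-carboxylate (ester exo)
Conditions: TMSCHN2 (2.5 equiv), PhMe/MeOH 4:1, rt
Reagents that add atoms: trimethylsilyldiazomethane, C[Si](C)(C)C=[N+]=[N-]
Why: O-Methylation of the vinylogous acid masks the diketone as a vinylogous ester and re-esterifies any C7 acid formed in the KOH work-up; the C2–OMe regioisomer, if formed, converges with the drawn C4–OMe isomer at step 13.

**Step 8**
Reactants: 12 vinylogous methyl ester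
Product: 13 methyl (7S)-3-iodo-4-methoxy-8,8-dimethyl-2,9-dioxobicyclo[3.3.1]non-3-ene-7-carboxylate
Conditions: NIS (1.1 equiv), MeCN, rt, dark
Reagents that add atoms: N-iodosuccinimide, O=C1CCC(=O)N1I
Why: Electrophilic α-iodination of the electron-rich vinylogous ester at C3, its only nucleophilic carbon, gives the cross-coupling handle.

**Step 9**
Reactants: 14 3,3-dimethyldihydrofuran-2(3H)-one (α,α-dimethyl-γ-butyrolactone)
Product: 15 4-chloro-2,2-dimethylbutanoyl chloride
Conditions: SOCl2, ZnCl2 (cat.), neat, 70 °C
Reagents that add atoms: thionyl chloride, ClS(Cl)=O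
Why: Lewis-acid-catalysed ring opening of the lactone by thionyl chloride (chloride attacks the O–CH2 carbon, the acyl end becomes the acid chloride) gives the C11–C14 chain with its two chlorides differentiated.

**Step 10**
Reactants: 15 4-chloro-2,2-dimethylbutanoyl chloride
Product: 16 5-chloro-3,3-dimethylpentan-2-one
Conditions: MeMgBr (1.05 equiv), Fe(acac)3 (3 mol%), THF, −78 °C
Reagents that add atoms: methylmagnesium bromide, C[Mg]Br
Why: Iron-catalysed acylation of the Grignard reagent by the acid chloride stops at the methyl ketone (C10–C11) and leaves the primary alkyl chloride untouched.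

**Step 11**
Reactants: 16 5-chloro-3,3-dimethylpentan-2-one
Product: 18 5-chloro-3,3-dimethylpent-1-en-2-yl trifluoromethanesulfonate, via potassium enolate 17 (not isolated)
Conditions: KHMDS, THF, −78 °C; PhNTf2, −78 → 0 °C
Reagents that add atoms: N-phenylbis(trifluoromethanesulfonimide), O=S(=O)(N(c1ccccc1)S(=O)(=O)C(F)(F)F)C(F)(F)F
Why: The ketone can enolise only towards its methyl group, so enolate O-triflation gives a single 1,1-disubstituted alkenyl triflate (future C11=C10).

**Step 12**
Reactants: 13 C3-iodo vinylogous ester; 18 alkenyl triflate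
Product: 21 methyl (7S)-3-(5-chloro-3,3-dimethylpent-1-en-2-yl)-4-methoxy-8,8-dimethyl-2,9-dioxobicyclo[3.3.1]non-3-ene-7-carboxylate, via C3-magnesium chloride 19 (not isolated), via C3-zinc chloride 20 (not isolated)
Conditions: i-PrMgCl·LiCl, THF, −78 °C; ZnCl2; then 18, Pd2(dba)3 (2.5 mol%), SPhos (10 mol%), THF, 50 °C
Reagents that add atoms: none
Why: Iodine–magnesium exchange at the activated C3 iodide, transmetalation to zinc and Negishi coupling with the alkenyl triflate (bulky biarylphosphine for two hindered sp2 partners) should form C3–C11 while ester, ketone and alkyl chloride are tolerated.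

**Step 13**
Reactants: 21 C3-alkenyl vinylogous ester
Product: 23 methyl (7S)-3',3',8,8-tetramethyl-2'-methylidene-2,4,9-trioxospiro[bicyclo[3.3.1]nonane-3,1'-cyclopentane]-7-carboxylate (C11 endo; C14 exo; ester exo), via lithium diketonate 22 (not isolated)
Conditions: LiCl (3 equiv), DMSO, 120 °C, N2 sweep
Reagents that add atoms: none
Why: Chloride-mediated SN2 demethylation of the vinylogous ester releases the C2/C4 diketonate, which closes the five-membered ring by 5-exo-tet C-alkylation at C14–Cl; C3 is set because only the exo face of the enolate is open (the endo face is blocked by ring B), which pushes C11 into the endo position, and O-alkylation would need a seven-membered ring.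

**Step 14**
Reactants: 23 spiro trione methyl ester
Product: 24 (7S)-3',3',8,8-tetramethyl-2'-methylidene-2,4,9-trioxospiro[bicyclo[3.3.1]nonane-3,1'-cyclopentane]-7-carboxylic acid
Conditions: LiI (10 equiv), EtOAc, reflux, dark; then 1 M HCl
Reagents that add atoms: none
Why: SN2 dealkylation of the methyl ester by iodide frees the C7 acid without a nucleophile attacking the non-enolisable 2,2-disubstituted 1,3-diketone, which hydroxide would cleave by retro-Claisen reaction.

**Step 15**
Reactants: 24 spiro trione acid; 25 N-hydroxyphthalimide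
Product: 26 1,3-dioxoisoindolin-2-yl (7S)-3',3',8,8-tetramethyl-2'-methylidene-2,4,9-trioxospiro[bicyclo[3.3.1]nonane-3,1'-cyclopentane]-7-carboxylate (exo-C7 redox-active ester)
Conditions: DIC, DMAP (cat.), CH2Cl2, rt
Reagents that add atoms: none
Why: Carbodiimide (Steglich-type) esterification gives the redox-active ester under neutral conditions.

**Step 16**
Reactants: 26 exo-C7 N-acyloxyphthalimide
Product: 27 bare tetracyclic trione (C7–C10 bond endo; C11–H on the C4/C5/C6 side; C1–H and C5–H free)
Conditions: undivided cell, RVC cathode, Mg anode, constant current (ca. 2.2 F/mol), n-Bu4NPF6 (0.1 M), DMF, rt, 5 mM in 26; HSCH2CO2Me (2.2 equiv) by syringe pump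
Reagents that add atoms: none
Why: Cathodic one-electron reduction of the N-acyloxyphthalimide gives a radical anion that fragments to phthalimide anion, CO2 and the secondary C7 radical, which adds to the unsubstituted alkene terminus C10; the tertiary C11 radical then takes a hydrogen atom from the thiol, and the thiyl radical is reduced to thiolate at the cathode. The closest known reaction type is the reductive decarboxylative radical cyclisation of redox-active esters onto unactivated alkenes with hydrogen-atom termination (photochemical and electroreductive variants). The single C7–C10 bond closes both seven-membered rings of the homoadamantane (C7–C10–C11–C3–C2–C1–C8 and C7–C10–C11–C3–C4–C5–C6) in a 7-endo-trig mode. C7 is set by the tether, because the planar radical can reach C10 only through its endo lobe, so the configuration of the starting ester is irrelevant; C11 is set by hydrogen delivery to the face that looks towards C6H2, the opposite face being screened by the C8 methyl group that lies over it. The step needs 7-endo over 6-exo attack and ring closure before hydrogen transfer to C7: the first should be secured by C11 being fully substituted and flanked by quaternary C3 and C12 while C10 lies in the path of C7 on the C3···C7 axis, the second by dilution and by keeping the thiol concentration low through slow addition.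

**Step 17**
Reactants: 27 bare tetracyclic trione; 28 geranyl bromide
Product: 30 C5-geranyl tetracyclic trione, via C5-lithio trione 29 (not isolated)
Conditions: LDA (1.1 equiv), THF, −78 °C; 28, −78 → −20 °C
Reagents that add atoms: none
Why: Bridgehead lithiation should occur at C5–H, which is flanked by C4=O and C9=O and is less hindered than C1–H next to the C8 gem-dimethyl group, and SN2 alkylation with the allylic bromide proceeds with retention because the cage holds the carbanion pyramidal.

**Step 18**
Reactants: 30 C5-geranyl tetracyclic trione; 31 isobutyryl chloride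
Product: 33 CNP0313870.1 (target), via C1-lithio trione 32 (not isolated)
Conditions: LiTMP (1.3 equiv), THF, −78 °C; 31, −78 → −40 °C
Reagents that add atoms: none
Why: The remaining bridgehead proton C1–H is removed by the stronger, more hindered amide base, and the bridgehead carbanion, which cannot delocalise onto oxygen (Bredt's rule), is C-acylated by the acid chloride with retention.

**Compound list**
1 | ethyl 2-methyl-4-oxocyclohex-2-ene-1-carboxylate (Hagemann's ester, racemic) | CCOC(=O)C1CCC(=O)C=C1C | starting material
2 | ethyl 2,2-dimethyl-4-oxocyclohexane-1-carboxylate (racemic) | CCOC(=O)C1CCC(=O)CC1(C)C | intermediate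
3 | 2,2-dimethyl-4-oxocyclohexane-1-carboxylic acid (racemic) | OC(=O)C1CCC(=O)CC1(C)C | intermediate
4 | 1-phenylethylamine (one enantiomer; structures 4 and 5 do not show its hand) | CC(N)c1ccccc1 | starting material
5 | 1-phenylethylammonium (S)-2,2-dimethyl-4-oxocyclohexane-1-carboxylate | CC([NH3+])c1ccccc1.O=C1CC[C@H](C([O-])=O)C(C)(C)C1 | intermediate
6 | (S)-2,2-dimethyl-4-oxocyclohexane-1-carboxylic acid | O=C1CC[C@H](C(=O)O)C(C)(C)C1 | intermediate
7 | methyl (S)-2,2-dimethyl-4-oxocyclohexane-1-carboxylate | O=C1CC[C@H](C(=O)OC)C(C)(C)C1 | intermediate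
8 | lithium (S)-4-(methoxycarbonyl)-5,5-dimethylcyclohex-1-en-1-olate | [Li+].[O-]C1=CC[C@H](C(=O)OC)C(C)(C)C1 | intermediate
9 | methyl (S)-6,6-dimethyl-4-(trimethylsilyloxy)cyclohex-3-ene-1-carboxylate | C[Si](C)(C)OC1=CC[C@H](C(=O)OC)C(C)(C)C1 | intermediate
10 | malonyl dichloride | ClC(=O)CC(Cl)=O | starting material
11 | methyl (7S)-4-hydroxy-8,8-dimethyl-2,9-dioxobicyclo[3.3.1]non-3-ene-7-carboxylate (ester exo) | [C@@H]12C[C@H](C(=O)OC)C(C)(C)[C@H](C2=O)C(=O)C=C1O | intermediate
12 | methyl (7S)-4-methoxy-8,8-dimethyl-2,9-dioxobicyclo[3.3.1]non-3-ene-7-carboxylate (ester exo) | [C@@H]12C[C@H](C(=O)OC)C(C)(C)[C@H](C2=O)C(=O)C=C1OC | intermediate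
13 | methyl (7S)-3-iodo-4-methoxy-8,8-dimethyl-2,9-dioxobicyclo[3.3.1]non-3-ene-7-carboxylate | [C@@H]12C[C@H](C(=O)OC)C(C)(C)[C@H](C2=O)C(=O)C(I)=C1OC | intermediate
14 | 3,3-dimethyldihydrofuran-2(3H)-one | CC1(C)CCOC1=O | starting material
15 | 4-chloro-2,2-dimethylbutanoyl chloride | CC(C)(CCCl)C(Cl)=O | intermediate
16 | 5-chloro-3,3-dimethylpentan-2-one | CC(=O)C(C)(C)CCCl | intermediate
17 | potassium 5-chloro-3,3-dimethylpent-1-en-2-olate | [K+].[O-]C(=C)C(C)(C)CCCl | intermediate
18 | 5-chloro-3,3-dimethylpent-1-en-2-yl trifluoromethanesulfonate | C=C(OS(=O)(=O)C(F)(F)F)C(C)(C)CCCl | intermediate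
19 | C3-magnesium chloride of vinylogous ester 12 | [C@@H]12C[C@H](C(=O)OC)C(C)(C)[C@H](C2=O)C(=O)C([Mg]Cl)=C1OC | intermediate
20 | C3-zinc chloride of vinylogous ester 12 | [C@@H]12C[C@H](C(=O)OC)C(C)(C)[C@H](C2=O)C(=O)C([Zn]Cl)=C1OC | intermediate
21 | methyl (7S)-3-(5-chloro-3,3-dimethylpent-1-en-2-yl)-4-methoxy-8,8-dimethyl-2,9-dioxobicyclo[3.3.1]non-3-ene-7-carboxylate | [C@@H]12C[C@H](C(=O)OC)C(C)(C)[C@H](C2=O)C(=O)C(C(=C)C(C)(C)CCCl)=C1OC | intermediate
22 | lithium C2/C4 diketonate of 21 (O-demethylated) | [C@@H]12C[C@H](C(=O)OC)C(C)(C)[C@H](C2=O)C(=O)C(C(=C)C(C)(C)CCCl)=C1[O-].[Li+] | intermediate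
23 | methyl (7S)-3',3',8,8-tetramethyl-2'-methylidene-2,4,9-trioxospiro[bicyclo[3.3.1]nonane-3,1'-cyclopentane]-7-carboxylate (C11 endo, C14 exo, ester exo) | [C@@H]12C[C@H](C(=O)OC)C(C)(C)[C@H](C2=O)C(=O)[C@@]3(C1=O)CCC(C)(C)C3=C | intermediate
24 | (7S)-3',3',8,8-tetramethyl-2'-methylidene-2,4,9-trioxospiro[bicyclo[3.3.1]nonane-3,1'-cyclopentane]-7-carboxylic acid | [C@@H]12C[C@H](C(=O)O)C(C)(C)[C@H](C2=O)C(=O)[C@@]3(C1=O)CCC(C)(C)C3=C | intermediate
25 | N-hydroxyphthalimide | ON1C(=O)c2ccccc2C1=O | starting material
26 | 1,3-dioxoisoindolin-2-yl ester of acid 24 (exo-C7 redox-active ester) | [C@@H]12C[C@H](C(=O)ON5C(=O)c6ccccc6C5=O)C(C)(C)[C@H](C2=O)C(=O)[C@@]3(C1=O)CCC(C)(C)C3=C | intermediate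
27 | bare tetracyclic trione (homoadamantane core with C7–C10–C11–C3 bridge and fused cyclopentane; 8,8,12,12-tetramethyl; C1–H, C5–H) | [C@@H]12C[C@H]3C[C@@H]4C(C)(C)CC[C@]4(C1=O)C(=O)[C@@H](C2=O)C3(C)C | intermediate
28 | geranyl bromide, (2E)-1-bromo-3,7-dimethylocta-2,6-diene | CC(C)=CCC/C(C)=C/CBr | starting material
29 | C5-lithio derivative of trione 27 | [Li][C@@]12C[C@H]3C[C@@H]4C(C)(C)CC[C@]4(C1=O)C(=O)[C@@H](C2=O)C3(C)C | intermediate
30 | C5-geranyl tetracyclic trione | CC(C)=CCC/C(C)=C/C[C@@]12C[C@H]3C[C@@H]4C(C)(C)CC[C@]4(C1=O)C(=O)[C@@H](C2=O)C3(C)C | intermediate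
31 | isobutyryl chloride (2-methylpropanoyl chloride) | CC(C)C(Cl)=O | starting material
32 | C1-lithio derivative of trione 30 | CC(C)=CCC/C(C)=C/C[C@@]12C[C@H]3C[C@@H]4C(C)(C)CC[C@]4(C1=O)C(=O)[C@@]([Li])(C2=O)C3(C)C | intermediate
33 | CNP0313870.1 (C5-geranyl, C1-isobutyryl tetracyclic trione) | CC(C)=CCC/C(C)=C/C[C@@]12C[C@H]3C[C@@H]4C(C)(C)CC[C@]4(C1=O)C(=O)[C@@](C(=O)C(C)C)(C2=O)C3(C)C | target

**Step count and risks**
Total: 18 steps. Longest linear sequence: 15 steps (steps 1–8 and 12–18); the side chain (steps 9–11) joins at step 12.

Steps most likely to fail: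

1. Step 16 (key step). Possible failures are:
   - hydrogen transfer to the C7 radical before ring closure;
   - attack at C11 (6-exo) instead of C10;
   - β-scission of the C8–C1 bond;
   - thiolysis of the active ester, or thiyl addition to the methylene group;
   - hydrogen delivery to the wrong face of C11.

   Fallback (sets out from 24, returns at 27): the acid is coupled with 1-hydroxypyridine-2(1H)-thione (DCC, DMAP, CH2Cl2, dark) to the O-acyl thiohydroxamate (Barton ester) F1. F1 is decomposed in refluxing benzene under a tungsten lamp while Bu3SnH/AIBN is added by syringe pump. The same C7 radical then arises in a tin-hydride chain, without electrode, thiol or thiolate, and the hydrogen-donor concentration can be held as low as the closure requires.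

2. Step 12. Transmetalation and reductive elimination between two hindered sp2 partners may be slow, so that protodemetalation of the C3-zinc species or decomposition of the triflate takes over.

   Fallback (sets out from 11 and 18, returns at 23): LDA (THF, −78 °C) eliminates triflic acid from 18 to give 5-chloro-3,3-dimethylpent-1-yne F2. In(OTf)3-catalysed Markovnikov addition of the C3–H of enol 11 across the terminal alkyne (hydroalkylation through an indium enolate, PhMe, 90 °C) gives the free C3-alkenyl diketone F3. K2CO3/NaI in DMSO then closes the cyclopentane from the exo face to give 23; this bypasses steps 7, 8 and 13.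

3. Step 18. Deprotonation at the congested C1 may be incomplete, or the hindered carbanion may be acylated slowly so that O-acylation or proton return competes.

   Fallback (sets out from 30, returns at 33): LiTMP, then isobutyraldehyde at −78 °C gives the bridgehead carbinol F4 (aldol-type addition with the smaller, more reactive electrophile; either carbinol epimer serves). Dess–Martin periodinane (CH2Cl2, rt) oxidises F4 to 33.

**Further compounds**
F1 | step 16 | 2-thioxopyridin-1(2H)-yl ester of acid 24 (Barton ester) | [C@@H]12C[C@H](C(=O)ON4C=CC=CC4=S)C(C)(C)[C@H](C2=O)C(=O)[C@@]3(C1=O)CCC(C)(C)C3=C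
F2 | step 12 | 5-chloro-3,3-dimethylpent-1-yne | C#CC(C)(C)CCCl
F3 | step 12 | methyl (7S)-3-(5-chloro-3,3-dimethylpent-1-en-2-yl)-4-hydroxy-8,8-dimethyl-2,9-dioxobicyclo[3.3.1]non-3-ene-7-carboxylate | [C@@H]12C[C@H](C(=O)OC)C(C)(C)[C@H](C2=O)C(=O)C(C(=C)C(C)(C)CCCl)=C1O
F4 | step 18 | C1-(1-hydroxy-2-methylpropyl) derivative of trione 30 (bridgehead carbinol) | CC(C)=CCC/C(C)=C/C[C@@]12C[C@H]3C[C@@H]4C(C)(C)CC[C@]4(C1=O)C(=O)[C@@](C(O)C(C)C)(C2=O)C3(C)C
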